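**Assumption:** the SMILES is read literally: an (S)-carbinol on a (3S,4R)-oxolane whose two side chains are cis.

## Retrosynthetic overview

1. Target ⇐ cis aryl ketone: catalyst-controlled ketone reduction sets the carbinol centre, then the two aryl pivalates are removed.
2. cis Aryl ketone ⇐ ring-contracting Wolff rearrangement of a 3-diazo-5-benzyl-oxan-4-one; the ketene is captured by an arylmagnesium reagent and the enolate is protonated kinetically (sets ring cis).
3. Diazoketone ⇐ (S)-3-benzyl-oxan-4-one ⇐ asymmetric hydrogenation of the arylidene ketone made from oxan-4-one and O-pivaloyl isovanillin.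
4. Both aryl units ⇐ 2-methoxyphenyl pivalate ⇐ catechol (OMe-directed iodination and formylation).
5. Ring order: arenes and the oxane ring are bought; the oxolane is the only ring made, last, by contraction of the oxane.

## Route

Step 1
Reactants: 1 catechol
Product: 2 guaiacol (2-methoxyphenol)
Conditions: MeI (1.0 equiv), K2CO3 (1.0 equiv), acetone, reflux
Reagents that add atoms: iodomethane, CI
Why: Williamson O-methylation of the catecholate; with one equivalent of MeI the mono-ether dominates and is separated from catechol and veratrole by pH-controlled extraction, and no stereocentre is involved.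

Step 2
Reactants: 2 guaiacol
Product: 3 2-methoxyphenyl pivalate
Conditions: PivCl, Et3N, DMAP (cat.), CH2Cl2, 0 °C to rt
Reagents that add atoms: pivaloyl chloride, CC(C)(C)C(=O)Cl
Why: DMAP-catalysed O-acylation; the pivalate masks the phenol and, being a much weaker donor than OMe, leaves OMe as the only director for the two later electrophilic substitutions.

Step 3
Reactants: 3 2-methoxyphenyl pivalate
Product: 4 5-iodo-2-methoxyphenyl pivalate
Conditions: NIS (1.05 equiv), TFA (cat.), MeCN, rt
Reagents that add atoms: N-iodosuccinimide, O=C1CCC(=O)N1I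
Why: Electrophilic aromatic iodination goes para to the methoxy group because the acyloxy oxygen is deactivated and the position ortho to OMe is hindered.

Step 4
Reactants: 3 2-methoxyphenyl pivalate
Product: 5 5-formyl-2-methoxyphenyl pivalate (O-pivaloyl isovanillin)
Conditions: Cl2CHOMe, TiCl4, CH2Cl2, −10 to 0 °C; H2O work-up
Reagents that add atoms: dichloromethyl methyl ether, COC(Cl)Cl; water, O
Why: Rieche formylation (electrophilic substitution by the TiCl4-activated chloro(methoxy)carbenium ion) para to OMe, followed by hydrolysis of the α-chloro ether on work-up.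

Step 5
Reactants: 5 5-formyl-2-methoxyphenyl pivalate; 6 oxan-4-one (tetrahydro-4H-pyran-4-one, 3 equiv)
Product: 7 (E)-3-{[4-methoxy-3-(pivaloyloxy)phenyl]methylidene}oxan-4-one
Conditions: pyrrolidine (20 mol %), AcOH (20 mol %), toluene, 4 Å MS, 60 °C
Reagents that add atoms: none
Why: Amine-catalysed crossed aldol (Claisen–Schmidt) condensation through the enamine of 6 with loss of water; excess 6 suppresses bis-condensation and the conjugated (E)-enone is the thermodynamic isomer.

Step 6
Reactants: 7 (E)-arylidene ketone
Product: 8 (3S)-3-{[4-methoxy-3-(pivaloyloxy)phenyl]methyl}oxan-4-one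
Conditions: [Ir(cod)(tBu-PHOX)]BArF (1 mol %), H2 (30 bar), CH2Cl2, rt
Reagents that add atoms: none
Why: Ir–phosphinooxazoline asymmetric hydrogenation of an exocyclic α-arylidene ketone, a known substrate class for this catalyst family; addition of H2 to one enantioface of the C=C sets C-3 as S (the ligand antipode that gives S is fixed by one analytical run), and the ketone and aryl ester are untouched.

Step 7
Reactants: 8 (3S)-3-benzyl ketone
Product: 11 (5S)-3-diazo-5-{[4-methoxy-3-(pivaloyloxy)phenyl]methyl}oxan-4-one, via lithium enolate 9 (not isolated), via trifluoroacetyl ketone 10 (not isolated)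
Conditions: LiHMDS, THF, −78 °C; CF3CO2CH2CF3, −78 °C; aq. HCl wash; then MsN3, Et3N, H2O, MeCN, rt
Reagents that add atoms: methanesulfonyl azide, CS(=O)(=O)N=[N+]=[N-]
Why: Danheiser detrifluoroacetylative diazo transfer (a Regitz-type transfer): LiHMDS deprotonates the less substituted CH2 kinetically so the stereocentre on the other side is never enolised, trifluoroacetylation activates that position, and MsN3/Et3N transfers N2 with loss of the trifluoroacetyl group.

Step 8
Reactants: 11 (5S)-diazoketone; 4 5-iodo-2-methoxyphenyl pivalate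
Product: 15 [(3S,4R)-4-{[4-methoxy-3-(pivaloyloxy)phenyl]methyl}oxolan-3-yl][4-methoxy-3-(pivaloyloxy)phenyl]methanone, via ketene 12 (not isolated), via arylmagnesium chloride 13 (not isolated), via magnesium enolate 14 (not isolated)
Conditions: 11, hν (365 nm), THF, −78 °C; add 13 (from 4, iPrMgCl·LiCl, THF, −20 °C), −78 °C; inverse quench into AcOH/THF, −78 °C
Reagents that add atoms: none
Why: Proposed new method: a telescoped photochemical Wolff ring contraction, arylmagnesium capture and kinetic protonation; light expels N2 and the ring carbon bearing the benzyl group shifts 1,2 from the carbonyl carbon to the carbene carbon with retention, contracting the oxane to the oxolane and giving ketene 12, which persists at −78 °C without a protic trap and adds 13 at its carbonyl carbon to give exocyclic enolate 14, whose neighbouring pseudoaxial benzyl group (A1,3 strain) blocks one face so the proton enters anti to it and the aroyl group ends cis to benzyl (3S); the closest known reactions are Wolff ring contractions trapped by alcohols or amines, additions of organolithium or Grignard reagents to isolated ketenes, and Zimmerman-type kinetic protonation of exocyclic enolates to the less stable cis ketones.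

Step 9
Reactants: 15 cis aryl ketone
Product: 17 (S)-[(3S,4R)-4-(3-hydroxy-4-methoxybenzyl)oxolan-3-yl](3-hydroxy-4-methoxyphenyl)methanol, via carbinol bis-pivalate 16 (not isolated)
Conditions: Me-CBS (0.3 equiv, the enantiomer that gives 16), BH3·SMe2, THF, −20 °C; MeOH quench, concentrate; then K2CO3 (0.3 equiv), MeOH, 40 °C
Reagents that add atoms: none
Why: Corey–Bakshi–Shibata reduction under catalyst control (aryl as the large group, the chosen catalyst enantiomer giving the S carbinol) under non-basic conditions that do not epimerise the cis α-centre, followed in the same flask by base-catalysed methanolysis (transesterification) of the two aryl pivalates.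

## Compound list

1 | catechol (benzene-1,2-diol) | Oc1ccccc1O | starting material
2 | guaiacol (2-methoxyphenol) | COc1ccccc1O | intermediate
3 | 2-methoxyphenyl pivalate | COc1ccccc1OC(=O)C(C)(C)C | intermediate
4 | 5-iodo-2-methoxyphenyl pivalate | COc1ccc(I)cc1OC(=O)C(C)(C)C | intermediate
5 | 5-formyl-2-methoxyphenyl pivalate | COc1ccc(C=O)cc1OC(=O)C(C)(C)C | intermediate
6 | oxan-4-one (tetrahydro-4H-pyran-4-one) | O=C1CCOCC1 | starting material
7 | (E)-3-{[4-methoxy-3-(pivaloyloxy)phenyl]methylidene}oxan-4-one | O=C1CCOC/C1=C\c1ccc(OC)c(OC(=O)C(C)(C)C)c1 | intermediate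
8 | (3S)-3-{[4-methoxy-3-(pivaloyloxy)phenyl]methyl}oxan-4-one | O=C1CCOC[C@@H]1Cc1ccc(OC)c(OC(=O)C(C)(C)C)c1 | intermediate
9 | lithium (3S)-3-{[4-methoxy-3-(pivaloyloxy)phenyl]methyl}-3,6-dihydro-2H-pyran-4-olate (kinetic enolate of 8) | [Li]OC1=CCOC[C@@H]1Cc1ccc(OC)c(OC(=O)C(C)(C)C)c1 | intermediate
10 | (3S)-3-{[4-methoxy-3-(pivaloyloxy)phenyl]methyl}-5-(trifluoroacetyl)oxan-4-one (C-5 not defined, largely enol) | O=C1C(C(=O)C(F)(F)F)COC[C@@H]1Cc1ccc(OC)c(OC(=O)C(C)(C)C)c1 | intermediate
11 | (5S)-3-diazo-5-{[4-methoxy-3-(pivaloyloxy)phenyl]methyl}oxan-4-one | O=C1C(=[N+]=[N-])COC[C@@H]1Cc1ccc(OC)c(OC(=O)C(C)(C)C)c1 | intermediate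
12 | [(4R)-4-{[4-methoxy-3-(pivaloyloxy)phenyl]methyl}oxolan-3-ylidene]methanone (ketene) | O=C=C1COC[C@@H]1Cc1ccc(OC)c(OC(=O)C(C)(C)C)c1 | intermediate
13 | [4-methoxy-3-(pivaloyloxy)phenyl]magnesium chloride (LiCl complex) | COc1ccc([Mg]Cl)cc1OC(=O)C(C)(C)C | intermediate
14 | chloromagnesium (E)-enolate of 15, (4R) | Cl[Mg]O/C(c1ccc(OC)c(OC(=O)C(C)(C)C)c1)=C2/COC[C@@H]2Cc3ccc(OC)c(OC(=O)C(C)(C)C)c3 | intermediate
15 | [(3S,4R)-4-{[4-methoxy-3-(pivaloyloxy)phenyl]methyl}oxolan-3-yl][4-methoxy-3-(pivaloyloxy)phenyl]methanone (cis) | COc1ccc(C[C@H]2COC[C@H]2C(=O)c2ccc(OC)c(OC(=O)C(C)(C)C)c2)cc1OC(=O)C(C)(C)C | intermediate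
16 | (S)-[(3S,4R)-4-{[4-methoxy-3-(pivaloyloxy)phenyl]methyl}oxolan-3-yl][4-methoxy-3-(pivaloyloxy)phenyl]methanol | COc1ccc(C[C@H]2COC[C@H]2[C@H](O)c2ccc(OC)c(OC(=O)C(C)(C)C)c2)cc1OC(=O)C(C)(C)C | intermediate
17 | (S)-[(3S,4R)-4-(3-hydroxy-4-methoxybenzyl)oxolan-3-yl](3-hydroxy-4-methoxyphenyl)methanol | COc1ccc(C[C@H]2COC[C@H]2[C@H](O)c2ccc(OC)c(O)c2)cc1O | target

## Step count and risks

Total step count: 9. Longest linear sequence: 8 steps (1, 2, 4, 5, 6, 7, 8, 9); step 3 is a one-step branch from 3.

Three steps most likely to fail: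

**Step 8 (the proposed new step).** Risks are loss of ketene 12 to dimer or to the 1,2-hydride-shift enone before capture, attack of 13 on residual 11, and incomplete cis selectivity or epimerisation on quench. The fallback uses known chemistry, sets out from 11 and comes back at 15. Compound 11 is irradiated in THF in the presence of N,O-dimethylhydroxylamine, a classical Wolff ring contraction with an amine trap, to give the cis Weinreb amide (3S,4R)-N-methoxy-N-methyl-4-{[4-methoxy-3-(pivaloyloxy)phenyl]methyl}oxolane-3-carboxamide F1. The cis isomer arises from kinetic C-protonation anti to the benzyl group; any trans isomer is removed by chromatography. Addition of 13 at −40 °C (Weinreb ketone synthesis) then gives 15.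

**Step 9.** The Felkin–Anh preference of 15 (hydride anti to the ring branch that carries the benzyl group) is expected to favour the R carbinol epimer, so the catalyst works against the substrate and the diastereomer ratio may be modest. The fallback sets the carbinol centre by aryl addition instead of hydride addition; it sets out from 11 and comes back at 16. Photolysis of 11 in THF with ethanethiol gives the cis thioester S-ethyl (3S,4R)-4-{[4-methoxy-3-(pivaloyloxy)phenyl]methyl}oxolane-3-carbothioate F2. Fukuyama reduction (Et3SiH, Pd/C, acetone, rt) gives the cis aldehyde (3S,4R)-4-{[4-methoxy-3-(pivaloyloxy)phenyl]methyl}oxolane-3-carbaldehyde F3 without base. Addition of 13 with MgBr2·OEt2 at −78 °C follows the same Felkin–Anh/1,3-chelate model, which for aryl addition to the aldehyde gives the S carbinol 16. Compound 16 is then methanolysed as in step 9 to give 17.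

**Step 6.** The enantioselectivity of the Ir hydrogenation on this oxygen-containing exocyclic enone is not secured, and step 5 can give some bis-arylidene ketone. The fallback is auxiliary-controlled alkylation; it sets out from 6 and 3 and comes back at 8, replacing steps 4 to 6. Compound 6 is condensed with RAMP to give the hydrazone (R)-N-(oxan-4-ylidene)-2-(methoxymethyl)pyrrolidin-1-amine F4. Compound 3 is bromomethylated para to OMe (HBr, paraformaldehyde, AcOH) to give 5-(bromomethyl)-2-methoxyphenyl pivalate F5. Deprotonation of F4 with LDA and alkylation with F5 at −100 °C (Enders alkylation; RAMP is the antipode expected to give the S ketone) gives the alkylated hydrazone F6, whose benzyl-bearing centre has the spatial arrangement of 8 (R by CIP in the hydrazone). Cleavage with saturated aqueous oxalic acid in ether gives 8.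

## Further compounds

F1 | step 8 | (3S,4R)-N-methoxy-N-methyl-4-{[4-methoxy-3-(pivaloyloxy)phenyl]methyl}oxolane-3-carboxamide | COc1ccc(C[C@H]2COC[C@H]2C(=O)N(C)OC)cc1OC(=O)C(C)(C)C
F2 | step 9 | S-ethyl (3S,4R)-4-{[4-methoxy-3-(pivaloyloxy)phenyl]methyl}oxolane-3-carbothioate | COc1ccc(C[C@H]2COC[C@H]2C(=O)SCC)cc1OC(=O)C(C)(C)C
F3 | step 9 | (3S,4R)-4-{[4-methoxy-3-(pivaloyloxy)phenyl]methyl}oxolane-3-carbaldehyde | COc1ccc(C[C@H]2COC[C@H]2C=O)cc1OC(=O)C(C)(C)C
F4 | step 6 | (R)-N-(oxan-4-ylidene)-2-(methoxymethyl)pyrrolidin-1-amine (RAMP hydrazone of 6) | COC[C@H]1CCCN1N=C1CCOCC1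
F5 | step 6 | 5-(bromomethyl)-2-methoxyphenyl pivalate | COc1ccc(CBr)cc1OC(=O)C(C)(C)C
F6 | step 6 | RAMP hydrazone of 8 (α-benzylated, C=N geometry not fixed) | COC[C@H]1CCCN1N=C1CCOC[C@@H]1Cc1ccc(OC)c(OC(=O)C(C)(C)C)c1
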